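**Same unit.** In millimolar per minute rather than percent, the earlier runs can be laid side by side. I divide X at 8.00 min by that time and call this the X output, the net amount of X gained per litre per minute, averaged over the run: 26.5 mM min⁻¹ in gamma, 26.8 mM min⁻¹ in beta, 29.5 mM min⁻¹ in zeta.

| flask | Z | Q | E | remark | time |
|---|---|---|---|---|---|
| beta | 1 M | 200 mM (held) | 0.25 mol% | run made earlier |  |
| gamma | 1 M | 200 mM (held) | 0.38 mol% | run made earlier |  |
| zeta | 2 M | 200 mM (held) | 0.5 mol% | run made earlier |  |
| flask | 1.0 M | 200 mM (held) | 0.5 mol% |  | 8.0 min |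

| run | time / min | X / % | Z / % |
|---|---|---|---|
| beta | 0.667 | 2.1 | 95.6 |
| beta | 1.33 | 4.3 | 91.6 |
| beta | 3.00 | 9.7 | 81.8 |
| beta | 8.00 | 21.4 | 54.3 |
| gamma | 1.00 | 3.3 | 94.1 |
| gamma | 3.00 | 9.8 | 81.6 |
| gamma | 5.00 | 15.1 | 70.0 |
| gamma | 8.00 | 21.2 | 54.3 |
| zeta | 1.00 | 2.3 | 96.4 |
| zeta | 3.00 | 4.7 | 88.1 |
| zeta | 5.00 | 7.8 | 80.8 |
| zeta | 8.00 | 11.8 | 70.2 |

(scatter of a reading: 0.3 percentage points)

- at the start none of Q is in solution

- Monday's: doubling the transfer coefficient of Q, all else as stated
- Wednesday's: doubling the amount of E, all else as stated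
- Saturday's: doubling the saturation concentration of Q, all else as stated

- X at 8.0 min, in percent of the Z charged
- the change that raises the amount of X at 8.0 min, in percent of the Z charged most ("none" if none brings more than 2 percentage points) (Monday's / Wednesday's / Saturday's / none)
- amount of X at 8.0 min, in percent of the Z charged, after Wednesday's

**Nearest run.** Gamma looks nearly like the flask, with the same Z and Q and a loading of 0.38 mol% against 0.5 mol%. From beta to gamma the loading rises 1.52 times, yet X at 8.00 min moves by 0.2 percentage points, less than the scatter of 0.3 points. So I treat X as zero order in E over this time. An output held steady integrates to a straight line: X equals output times time, divided by the Z charged. For the flask, with gamma's output, that gives me 21.2 %. The output is an average, though: gamma's first reading gives 33.0 mM min⁻¹, faster than the average, so X slows along the gamma run.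

**The forecast.** It gives 21.4 % (range 20.3 % to 22.6 %) and 21.7 % after Wednesday's, on the ground that “X looks capped by Q supply from the gas, with dissolved Q staying low”, and it picks Saturday's. My reckoned figure stands 0.2 points below its value for the flask, less than the scatter of 0.3 points.

**The result.** The flask gives 21.4 %, and 21.0 % after Wednesday's. The strongest change is Saturday's, worth 16 points, against 13 points for Monday's.

    Q ⇌ D, rate k1*(csat - [D]) (kL = 0.00490 s⁻¹)
    Z + D ⇌ G (K = 13.0 M⁻¹, k = 0.0450 M⁻¹ s⁻¹)
    Z ⇌ L (K = 1.20, k = 2.00 × 10⁻⁴ s⁻¹)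
    2 E ⇌ J, settled at all times (K = 69.0 M⁻¹)
    Z + D ⇌ X (K = 13.0 M⁻¹, k = 0.120 M⁻¹ s⁻¹)
    X + E ⇌ G + E, rate k6*[E]*[X] forward; the back reaction follows from the equilibrium constant (k = 0.540 M⁻¹ s⁻¹)

**Later reading.** The flask's own output is 26.8 mM min⁻¹, beside gamma's 26.5 mM min⁻¹. A neighbouring flask differs only in being read at 15 min. Gamma's output carried to that time gives 39.7 %. That neighbour holds 32.1 % X, an output of 21.4 mM min⁻¹, less than gamma's.

The readings were generated by integration with made-up constants, and the scatter is random.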